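**Retrosynthetic overview**

1. Ring A (the spiro triketone ring: C1 spiro, C2=O, C3, C4–O, C5 gem-diprenyl, C6=O) is made last, by a two-atom ring expansion of 3-ethoxy-4,4-diprenylcyclobut-2-enone. The bond between its carbonyl carbon and its gem-diprenyl carbon is cut, and the enolate carbon of a hydrindane ester plus its ester carbonyl are inserted (new bonds C1–C2 and C5–C6).
2. The feature that allows this: the spiro carbon lies between two ring carbonyls and the carbon across the ring is quaternary, so C2–C3–C4–C5 maps onto a 3-alkoxy-4,4-dialkylcyclobutenone and C6–C1 onto an ester enolate. The insertion is unsymmetrical, so it also fixes the configuration of the spiro carbon.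
3. Rings B and C (the trans-hydrindane) are closed together by an intramolecular Diels–Alder reaction of a trienoate made from (R)-linalool, which supplies the carbinol stereocentre and all ten terpenoid carbons.
4. Stereochemical relay: the axial ester of the cycloadduct steers O2 to the equatorial side of the C4' radical (axial methyl); that axial methyl then steers the cyclobutenone to the equatorial side of the ester enolate.
5. Order of ring formation: cyclobutenone (fragment), rings B + C (step 7), ring A (step 10); the acetyl group follows by O-to-C acyl shift and the hydroperoxide is unmasked last.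

Key step: step 10

Remarks: (R)-(−)-linalool of high enantiomeric purity is assumed. The β-triketone is drawn in the tautomer of the target SMILES. Bicyclic esters use indene locants (C1 carbinol, C3a, C4 peroxy carbon, C6 ester carbon, C7a); in the spiro compounds these locants are primed and ring A is numbered as in line 1.

**Step 1**
Reactants: 1 diethyl malonate; 2 1-bromo-3-methylbut-2-ene (prenyl bromide)
Product: 4 diethyl 2,2-bis(3-methylbut-2-en-1-yl)malonate, via diethyl 2-(3-methylbut-2-en-1-yl)malonate 3 (not isolated)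
Conditions: NaH (2.2 equiv), 2 (2.2 equiv in total), THF/DMF, 0 °C to rt
Reagents that add atoms: 1-bromo-3-methylbut-2-ene (second equivalent), CC(C)=CCBr
Why: Double C-alkylation of the malonate enolate by two equivalents of the allylic bromide (malonic ester synthesis), the mono-prenyl malonate 3 being deprotonated and alkylated again in the same flask; no stereocentre is formed.

**Step 2**
Reactants: 4 diethyl 2,2-bis(3-methylbut-2-en-1-yl)malonate
Product: 6 5-methyl-2-(3-methylbut-2-en-1-yl)hex-4-enoic acid, via diprenylmalonic acid 5 (not isolated)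
Conditions: KOH, EtOH/H2O, reflux; aq. HCl, 0 °C; then pyridine, 115 °C
Reagents that add atoms: potassium hydroxide, [K+].[OH-]
Why: Saponification followed by decarboxylation of the geminal diacid in pyridine (malonic ester synthesis) should leave the trisubstituted alkenes untouched.

**Step 3**
Reactants: 6 5-methyl-2-(3-methylbut-2-en-1-yl)hex-4-enoic acid; 7 ethoxyethyne (ethoxyacetylene)
Product: 10 3-ethoxy-4,4-bis(3-methylbut-2-en-1-yl)cyclobut-2-en-1-one, via acid chloride 8 (not isolated), via diprenylketene 9 (not isolated)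
Conditions: (COCl)2, DMF (cat.), CH2Cl2, 0 °C to rt; evaporate; then 7, Et3N, Et2O, rt to 35 °C
Reagents that add atoms: none
Why: Dehydrochlorination of the acid chloride gives the dialkylketene, which should undergo the regioselective [2+2] cycloaddition with the ynol ether (nucleophilic alkyne carbon to the ketene carbonyl carbon) to the 3-ethoxycyclobutenone.

**Step 4**
Reactants: 11 (R)-linalool [(3R)-3,7-dimethylocta-1,6-dien-3-ol]
Product: 12 (3R)-3,7-dimethyl-3-[(triethylsilyl)oxy]octa-1,6-diene
Conditions: Et3SiOTf, 2,6-lutidine, CH2Cl2, −78 to 0 °C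
Reagents that add atoms: triethylsilyl trifluoromethanesulfonate, CC[Si](CC)(CC)OS(=O)(=O)C(F)(F)F
Why: Silylation of the hindered tertiary alcohol with a silyl triflate; the stereocentre is not touched.

**Step 5**
Reactants: 12 (3R)-3,7-dimethyl-3-[(triethylsilyl)oxy]octa-1,6-diene
Product: 14 (2E,6R)-2,6-dimethyl-6-[(triethylsilyl)oxy]octa-2,7-dienal, via allylic alcohol 13 (not isolated)
Conditions: SeO2 (0.5 equiv), t-BuOOH, salicylic acid (cat.), CH2Cl2, rt; then MnO2, CH2Cl2, rt
Reagents that add atoms: selenium dioxide, O=[Se]=O; tert-butyl hydroperoxide, CC(C)(C)OO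
Why: Selenium dioxide allylic oxidation (ene reaction, then [2,3]-sigmatropic shift) selects the (E)-methyl group of the trisubstituted alkene, the vinyl group having no allylic hydrogen, and MnO2 takes the allylic alcohol to the enal.

**Step 6**
Reactants: 14 (2E,6R)-2,6-dimethyl-6-[(triethylsilyl)oxy]octa-2,7-dienal; 15 methyl (triphenylphosphoranylidene)acetate
Product: 16 methyl (2E,4E,8R)-4,8-dimethyl-8-[(triethylsilyl)oxy]deca-2,4,9-trienoate
Conditions: CH2Cl2, rt
Reagents that add atoms: none
Why: Wittig olefination with a stabilised ylide should give the (E)-enoate and thus the (E,E)-dienoate.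

**Step 7**
Reactants: 16 methyl (2E,4E,8R)-4,8-dimethyl-8-[(triethylsilyl)oxy]deca-2,4,9-trienoate
Product: 17 methyl (1R)-1,4-dimethyl-1-[(triethylsilyl)oxy]-2,3,3a,6,7,7a-hexahydro-1H-indene-6-carboxylate (3a-H and 7a-H trans; 1-CH3 and 6-CO2Me on the face of 7a-H)
Conditions: toluene, BHT (cat.), 180 °C, sealed tube
Reagents that add atoms: none
Why: Thermal intramolecular Diels–Alder reaction of a 1,3,8-nonatriene closes rings B and C at once: the (E,E)-diene places the ester cis to the C3a–C3 bond (axial, on the face of 7a-H), the exo-tether transition state favoured by the diene methyl next to the tether-bearing terminus and by the quaternary allylic carbon should give the trans ring fusion, and the allylic C–O bond lying inside with the methyl anti to the diene should place 7a-H cis to the C1 methyl.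

**Step 8**
Reactants: 17 methyl (1R)-1,4-dimethyl-1-[(triethylsilyl)oxy]-2,3,3a,6,7,7a-hexahydro-1H-indene-6-carboxylate
Product: 19 methyl 4-hydroperoxy-1,4-dimethyl-1-[(triethylsilyl)oxy]octahydro-1H-indene-6-carboxylate (trans-fused; 4-CH3 axial on the face of 7a-H, 4-OOH equatorial), via triethylsilyl peroxide 18 (not isolated)
Conditions: Co(thd)2 (thd = 2,2,6,6-tetramethylheptane-3,5-dionate, 5 mol %), O2 (1 atm), Et3SiH, ClCH2CH2Cl, rt; then K2CO3, MeOH, 0 °C
Reagents that add atoms: dioxygen, O=O
Why: Isayama–Mukaiyama hydroperoxysilylation: Markovnikov hydrogen-atom transfer from a cobalt hydride to C5 gives the tertiary C4 radical, which should be trapped by O2 on the face opposite the axial C6 ester (1,3-diaxial shielding), making the peroxy group equatorial and the methyl axial, and carbonate in methanol then cleaves only the silyl peroxide.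

**Step 9**
Reactants: 19 methyl 4-hydroperoxy-1,4-dimethyl-1-[(triethylsilyl)oxy]octahydro-1H-indene-6-carboxylate
Product: 20 methyl 4-[(tert-butyldiphenylsilyl)peroxy]-1,4-dimethyl-1-[(triethylsilyl)oxy]octahydro-1H-indene-6-carboxylate
Conditions: t-BuPh2SiCl, imidazole, DMF, 0 °C to rt
Reagents that add atoms: tert-butyl(chloro)diphenylsilane, CC(C)(C)[Si](Cl)(c1ccccc1)c1ccccc1
Why: Silylation of the acidic, unhindered terminal oxygen of the hydroperoxide gives a silyl peroxide that should tolerate amide base, dilute acid and acylation.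

**Step 10**
Reactants: 20 methyl 4-[(tert-butyldiphenylsilyl)peroxy]-1,4-dimethyl-1-[(triethylsilyl)oxy]octahydro-1H-indene-6-carboxylate; 10 3-ethoxy-4,4-bis(3-methylbut-2-en-1-yl)cyclobut-2-en-1-one
Product: 24 4'-[(tert-butyldiphenylsilyl)peroxy]-4-ethoxy-1',4'-dimethyl-5,5-bis(3-methylbut-2-en-1-yl)-1'-[(triethylsilyl)oxy]octahydrospiro[cyclohex-3-ene-1,6'-indene]-2,6-dione (C6=O axial on the face of 7a'-H, C2=O equatorial), via lithium enolate 21 (not isolated), via lithium cyclobutenolate 22 (not isolated), via lithium dienolate 23 (not isolated)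
Conditions: LiN(i-Pr)2 (1.15 equiv), THF, −78 °C; then 10, −78 °C to rt; aq. NH4Cl
Reagents that add atoms: none
Why: Proposed new method: the lithium enolate of 20 adds to the strained carbonyl of cyclobutenone 10, the cyclobutenolate 22 undergoes oxyanion-accelerated conrotatory 4π ring opening (oxide outward, hydrindanyl group inward) to the (E)-dienolate 23, in which the hydrindanyl carbon is cis to the ethoxy-bearing carbon, and the γ-carbon of 23 (the gem-diprenyl carbon) acylates itself with the methyl ester, so the four-membered ring grows by two atoms into ring A; the closest known reaction types are the 1,2-addition of organolithiums to 3-alkoxycyclobutenones, the alkoxide-accelerated electrocyclic opening of cyclobutenols, the annulation of lithium enolates with vinylketenes and the Dieckmann condensation. Ring A is the only ring closed, by 6-exo-trig attack of the dienolate γ-carbon on the ester carbonyl. The spiro carbon is the only new stereocentre and is set in the addition: the axial C4 methyl and the axial 7a-H block the upper face of the exocyclic enolate, so the cyclobutenone should enter equatorially and the ester stay axial, which puts C2 equatorial and C6 (next to the diprenyl carbon) axial as in the target. The step needs 1,2- and not 1,4-addition (hard lithium enolate, strained ketone), closure through carbon (only the γ-carbon reaches the ester through a six-membered transition state), the correct orientation of ring A (fixed by connectivity: the old carbonyl carbon is bonded to the spiro carbon, the diprenyl carbon closes onto the ester) and survival of the peroxide (hindered tertiary silyl peroxide, low temperature).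

**Step 11**
Reactants: 24 (spiro vinylogous ester)
Product: 25 4'-[(tert-butyldiphenylsilyl)peroxy]-1',4-dihydroxy-1',4'-dimethyl-5,5-bis(3-methylbut-2-en-1-yl)octahydrospiro[cyclohex-3-ene-1,6'-indene]-2,6-dione (enol form of the 2,4,6-trione)
Conditions: 1 M aq. HCl, THF, rt
Reagents that add atoms: water, O
Why: Acid hydrolysis of the vinylogous ester (C3 protonation, water addition at C4, loss of ethanol) should free the enolised 1,3-diketone and remove the triethylsilyl ether, while the hindered silyl peroxide and the prenyl groups should survive dilute acid at room temperature.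

**Step 12**
Reactants: 25 (enolised trione)
Product: 27 3-acetyl-4'-[(tert-butyldiphenylsilyl)peroxy]-1',4-dihydroxy-1',4'-dimethyl-5,5-bis(3-methylbut-2-en-1-yl)octahydrospiro[cyclohex-3-ene-1,6'-indene]-2,6-dione, via enol acetate 26 (not isolated)
Conditions: AcCl (1.1 equiv), Et3N, CH2Cl2, 0 °C; then DMAP (0.3 equiv), MeCN, 40 °C
Reagents that add atoms: acetyl chloride, CC(Cl)=O
Why: O-acetylation of the acidic enol followed by DMAP-mediated O-to-C acyl migration to C3, driven by the stability of the 2-acyl-1,3-dione; the tertiary alcohol should not be acylated under these conditions.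

**Step 13**
Reactants: 27 (silyl peroxide of the target)
Product: 28 CNP0149131.2, 3-acetyl-4'-hydroperoxy-1',4-dihydroxy-1',4'-dimethyl-5,5-bis(3-methylbut-2-en-1-yl)octahydrospiro[cyclohex-3-ene-1,6'-indene]-2,6-dione (spiro C1 R, C1' R, C3a' R, C4' R, C7a' S for the tautomer drawn)
Conditions: HF·pyridine, THF, 0 °C
Reagents that add atoms: none
Why: Fluoride-assisted cleavage of the Si–O bond of the silyl peroxide should release the tertiary hydroperoxide without touching the prenyl groups, the tertiary alcohol or the enolised triketone.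

**Compound list**

1 | diethyl malonate | CCOC(=O)CC(=O)OCC | starting material
2 | 1-bromo-3-methylbut-2-ene | CC(C)=CCBr | starting material
3 | diethyl 2-(3-methylbut-2-en-1-yl)malonate | CCOC(=O)C(CC=C(C)C)C(=O)OCC | intermediate
4 | diethyl 2,2-bis(3-methylbut-2-en-1-yl)malonate | CCOC(=O)C(CC=C(C)C)(CC=C(C)C)C(=O)OCC | intermediate
5 | 2,2-bis(3-methylbut-2-en-1-yl)malonic acid | OC(=O)C(CC=C(C)C)(CC=C(C)C)C(O)=O | intermediate
6 | 5-methyl-2-(3-methylbut-2-en-1-yl)hex-4-enoic acid | CC(C)=CCC(CC=C(C)C)C(O)=O | intermediate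
7 | ethoxyethyne | CCOC#C | starting material
8 | 5-methyl-2-(3-methylbut-2-en-1-yl)hex-4-enoyl chloride | CC(C)=CCC(CC=C(C)C)C(Cl)=O | intermediate
9 | bis(3-methylbut-2-en-1-yl)ketene | CC(C)=CCC(CC=C(C)C)=C=O | intermediate
10 | 3-ethoxy-4,4-bis(3-methylbut-2-en-1-yl)cyclobut-2-en-1-one | CCOC1=CC(=O)C1(CC=C(C)C)CC=C(C)C | intermediate
11 | (R)-linalool | CC(C)=CCC[C@@](C)(O)C=C | starting material
12 | (3R)-3,7-dimethyl-3-[(triethylsilyl)oxy]octa-1,6-diene | CC(C)=CCC[C@@](C)(O[Si](CC)(CC)CC)C=C | intermediate
13 | (2E,6R)-2,6-dimethyl-6-[(triethylsilyl)oxy]octa-2,7-dien-1-ol | OC/C(C)=C/CC[C@@](C)(O[Si](CC)(CC)CC)C=C | intermediate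
14 | (2E,6R)-2,6-dimethyl-6-[(triethylsilyl)oxy]octa-2,7-dienal | O=C/C(C)=C/CC[C@@](C)(O[Si](CC)(CC)CC)C=C | intermediate
15 | methyl (triphenylphosphoranylidene)acetate | COC(=O)C=P(c1ccccc1)(c1ccccc1)c1ccccc1 | starting material
16 | methyl (2E,4E,8R)-4,8-dimethyl-8-[(triethylsilyl)oxy]deca-2,4,9-trienoate | COC(=O)/C=C/C(C)=C/CC[C@@](C)(O[Si](CC)(CC)CC)C=C | intermediate
17 | trans-fused hexahydroindene ester (cycloadduct) | COC(=O)[C@H]1C[C@H]2[C@@H](CC[C@@]2(C)O[Si](CC)(CC)CC)C(C)=C1 | intermediate
18 | triethylsilyl peroxide of 19 | COC(=O)[C@H]1C[C@H]2[C@@H](CC[C@@]2(C)O[Si](CC)(CC)CC)[C@](C)(OO[Si](CC)(CC)CC)C1 | intermediate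
19 | hydroperoxy ester | COC(=O)[C@H]1C[C@H]2[C@@H](CC[C@@]2(C)O[Si](CC)(CC)CC)[C@](C)(OO)C1 | intermediate
20 | tert-butyldiphenylsilyl peroxy ester | COC(=O)[C@H]1C[C@H]2[C@@H](CC[C@@]2(C)O[Si](CC)(CC)CC)[C@](C)(OO[Si](c3ccccc3)(c3ccccc3)C(C)(C)C)C1 | intermediate
21 | lithium enolate of 20 | [Li+].COC([O-])=C1C[C@H]2[C@@H](CC[C@@]2(C)O[Si](CC)(CC)CC)[C@](C)(OO[Si](c3ccccc3)(c3ccccc3)C(C)(C)C)C1 | intermediate
22 | lithium cyclobutenolate (1,2-adduct) | [Li+].COC(=O)[C@]1(C[C@H]2[C@@H](CC[C@@]2(C)O[Si](CC)(CC)CC)[C@](C)(OO[Si](c3ccccc3)(c3ccccc3)C(C)(C)C)C1)C4([O-])C=C(OCC)C4(CC=C(C)C)CC=C(C)C | intermediate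
23 | lithium (E)-dienolate (ring-opened; hydrindanyl carbon cis to the ethoxy-bearing carbon) | [Li+].COC(=O)[C@]1(C[C@H]2[C@@H](CC[C@@]2(C)O[Si](CC)(CC)CC)[C@](C)(OO[Si](c3ccccc3)(c3ccccc3)C(C)(C)C)C1)/C([O-])=C\C(OCC)=C(CC=C(C)C)CC=C(C)C | intermediate
24 | spiro vinylogous ester (ring A closed) | CCOC1=CC(=O)[C@@]2(C[C@H]3[C@@H](CC[C@@]3(C)O[Si](CC)(CC)CC)[C@](C)(OO[Si](c4ccccc4)(c4ccccc4)C(C)(C)C)C2)C(=O)C1(CC=C(C)C)CC=C(C)C | intermediate
25 | enolised spiro trione, silyl peroxide | OC1=CC(=O)[C@@]2(C[C@H]3[C@@H](CC[C@@]3(C)O)[C@](C)(OO[Si](c4ccccc4)(c4ccccc4)C(C)(C)C)C2)C(=O)C1(CC=C(C)C)CC=C(C)C | intermediate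
26 | enol acetate of 25 (one of two regioisomers that converge) | CC(=O)OC1=CC(=O)[C@@]2(C[C@H]3[C@@H](CC[C@@]3(C)O)[C@](C)(OO[Si](c4ccccc4)(c4ccccc4)C(C)(C)C)C2)C(=O)C1(CC=C(C)C)CC=C(C)C | intermediate
27 | tert-butyldiphenylsilyl peroxide of the target | CC(=O)C1=C(O)C(CC=C(C)C)(CC=C(C)C)C(=O)[C@]2(C[C@H]3[C@@H](CC[C@@]3(C)O)[C@](C)(OO[Si](c4ccccc4)(c4ccccc4)C(C)(C)C)C2)C1=O | intermediate
28 | CNP0149131.2 | CC(=O)C1=C(O)C(CC=C(C)C)(CC=C(C)C)C(=O)[C@]2(C[C@H]3[C@@H](CC[C@@]3(C)O)[C@](C)(OO)C2)C1=O | target

**Step count and risks**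

Total: 13 steps. Longest linear sequence: 10 steps (steps 4 to 13, from (R)-linalool); the cyclobutenone takes 3 steps.

Steps most likely to fail:

1. Step 10 (proposed new method). The fully substituted enolate may not add to the hindered cyclobutenone carbonyl, or the dienolate may be quenched before the congested Dieckmann closure. Fallback, from 20 and 10 back to 24, in two stages of known chemistry: lithium enolate 21 is generated as before, and 10 is opened by irradiation (350 nm, THF, −78 °C) to the vinylketene F1, which is the known photochemical opening of cyclobutenones. The enolate is acylated at the unhindered ketene carbon (known C-acylation of lithium ester enolates by ketenes); a cold quench gives the open-chain β-keto ester F2. KOt-Bu in THF then closes ring A in a separate Dieckmann condensation to 24.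

2. Step 8. Facial selectivity of O2 capture at C4 may be poor, or the doubly activated C6–H may be autoxidised. Fallback, from 17 back to 24, with the peroxide introduced after ring A and the prenyl groups after that: 17 is annulated under the step 10 conditions with commercial 3-ethoxycyclobut-2-en-1-one (CCOC1=CC(=O)C1) to the spiro enone F3, which has no C6'–H and whose axial ring-A carbonyl shields the upper face of C4'. Co(thd)2/O2/Et3SiH gives the triethylsilyl peroxide F4 and K2CO3/MeOH the hydroperoxide F5. t-BuPh2SiCl/imidazole gives the silyl peroxide F6. Two rounds of LiN(i-Pr)2 and prenyl bromide 2 at C5, the only enolisable position, lead through the mono-prenyl compound F7 to 24.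

3. Step 11. The silyl peroxide protecting group may be lost during the acid hydrolysis. Fallback, from 24 to 28, without peroxide protection: prolonged aq. HCl/THF removes all three silyl groups and the enol ether to give the free hydroperoxy trione F8. Excess Ac2O/Et3N/DMAP acetylates the enol oxygen and the hydroperoxide to give F9, and the DMAP-mediated O-to-C shift gives the C-acetyl peroxyacetate F10. K2CO3 in MeOH at 0 °C then cleaves the perester to 28.

**Further compounds**

F1 | step 10 | 3-ethoxy-4-(3-methylbut-2-en-1-yl)-7-methylocta-1,3,6-trien-1-one (vinylketene) | O=C=CC(OCC)=C(CC=C(C)C)CC=C(C)C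
F2 | step 10 | open-chain β-keto ester | COC(=O)[C@]1(C[C@H]2[C@@H](CC[C@@]2(C)O[Si](CC)(CC)CC)[C@](C)(OO[Si](c3ccccc3)(c3ccccc3)C(C)(C)C)C1)C(=O)CC(OCC)=C(CC=C(C)C)CC=C(C)C
F3 | step 8 | spiro enone without prenyl groups (C4'=C5' alkene) | CCOC1=CC(=O)[C@@]2(C[C@H]3[C@@H](CC[C@@]3(C)O[Si](CC)(CC)CC)C(C)=C2)C(=O)C1
F4 | step 8 | triethylsilyl peroxide of F5 | CCOC1=CC(=O)[C@@]2(C[C@H]3[C@@H](CC[C@@]3(C)O[Si](CC)(CC)CC)[C@](C)(OO[Si](CC)(CC)CC)C2)C(=O)C1
F5 | step 8 | spiro hydroperoxide without prenyl groups | CCOC1=CC(=O)[C@@]2(C[C@H]3[C@@H](CC[C@@]3(C)O[Si](CC)(CC)CC)[C@](C)(OO)C2)C(=O)C1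
F6 | step 8 | tert-butyldiphenylsilyl peroxide of F5 | CCOC1=CC(=O)[C@@]2(C[C@H]3[C@@H](CC[C@@]3(C)O[Si](CC)(CC)CC)[C@](C)(OO[Si](c4ccccc4)(c4ccccc4)C(C)(C)C)C2)C(=O)C1
F7 | step 8 | mono-prenyl compound (both C5 epimers) | CCOC1=CC(=O)[C@@]2(C[C@H]3[C@@H](CC[C@@]3(C)O[Si](CC)(CC)CC)[C@](C)(OO[Si](c4ccccc4)(c4ccccc4)C(C)(C)C)C2)C(=O)C1CC=C(C)C
F8 | step 11 | free hydroperoxy trione (enol form) | OC1=CC(=O)[C@@]2(C[C@H]3[C@@H](CC[C@@]3(C)O)[C@](C)(OO)C2)C(=O)C1(CC=C(C)C)CC=C(C)C
F9 | step 11 | enol acetate peroxyacetate | CC(=O)OC1=CC(=O)[C@@]2(C[C@H]3[C@@H](CC[C@@]3(C)O)[C@](C)(OOC(C)=O)C2)C(=O)C1(CC=C(C)C)CC=C(C)C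
F10 | step 11 | C-acetyl peroxyacetate | CC(=O)C1=C(O)C(CC=C(C)C)(CC=C(C)C)C(=O)[C@]2(C[C@H]3[C@@H](CC[C@@]3(C)O)[C@](C)(OOC(C)=O)C2)C1=O
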